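The benzene ring is numbered C1 (hydroxyethyl sulfate chain), C2 and C3 (Br), C4 and C5 (OH), C6 (H). The contiguous run C1–C2–C3–C4 is taken intact from the four carbons of mucobromic acid, so both bromines and the C4 oxygen are in place before the ring exists and no arene bromination is needed. The route rests on cutting C1–C6 and C4–C5: a 3,4-dibromo-2-silyloxyfuran carrying a CH2CO2Me arm at the other α-carbon adds acrolein in a (4+2) cycloaddition, and acid collapse of the oxa-bridged adduct with loss of water delivers the benzene ring as a salicylaldehyde whose formyl group is a masked C5 hydroxyl.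

Key step: step 3

Assumption: the target is drawn as the free hydrogen sulfate, so it is released in that form by cation exchange of the first-formed pyridinium salt; because free alkyl hydrogen sulfates hydrolyse on standing, it would be kept cold or neutralised for storage.

Step 1
Reactants: 1 mucobromic acid; 2 1-(tert-butyldimethylsilyloxy)-1-methoxyethene
Product: 3 methyl 2-(3,4-dibromo-5-oxo-2,5-dihydrofuran-2-yl)acetate (racemic)
Conditions: 2 (2 equiv), ZnCl2 (0.3 equiv), Et2O–CH2Cl2, 0 °C to rt; aq. NH4Cl
Reagents that add atoms: none
Why: Lewis-acid-mediated Mukaiyama aldol-type addition of the silyl ketene acetal to the lactol carbon of the mucohalic acid (reacting through its ring-opened aldehyde form) followed by relactonisation is a known entry to γ-substituted dihalobutenolides; the new γ-stereocenter forms as a racemate and is erased in step 2.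

Step 2
Reactants: 3 methyl 2-(3,4-dibromo-5-oxo-2,5-dihydrofuran-2-yl)acetate
Product: 4 methyl 2-[3,4-dibromo-5-(tert-butyldimethylsilyloxy)furan-2-yl]acetate
Conditions: TBSOTf (1.2 equiv), i-Pr2NEt (1.5 equiv), CH2Cl2, −78 to 0 °C; pentane, filter, concentrate, use crude
Reagents that add atoms: tert-butyldimethylsilyl trifluoromethanesulfonate (TBSOTf), CC(C)(C)[Si](C)(C)OS(=O)(=O)C(F)(F)F
Why: Soft enolisation, in which the silyl triflate activates the lactone carbonyl and the amine removes the doubly activated γ-hydrogen to give the aromatic 2-silyloxyfuran, is routine for halogenated butenolides, and the hindered non-nucleophilic base is chosen so that it does not displace the β-bromine.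

Step 3
Reactants: 4 methyl 2-[3,4-dibromo-5-(tert-butyldimethylsilyloxy)furan-2-yl]acetate; 5 acrolein
Product: 8 methyl 2-(2,3-dibromo-5-formyl-4-hydroxyphenyl)acetate, via oxanorbornene cycloadduct 6 (not isolated), via hydroxycyclohexenone 7 (not isolated)
Conditions: 5 (4 equiv), BHT (cat.), PhMe, rt to 60 °C; then 1 M HCl, THF, rt
Reagents that add atoms: none
Why: The electron-rich 2-silyloxyfuran serves as the diene in a thermal, asynchronous Diels–Alder reaction in which its chain-bearing α-carbon (ring C1) bonds to the β-carbon of acrolein (C6) and its silyloxy-bearing carbon (C4) bonds to the formyl-bearing carbon (C5); aqueous acid then opens the bridging silyl ketal of 6 to hydroxy-enone 7, whose enolised formyl ketone is an arene hydrate that loses water (C1 hydroxyl, C6 hydrogen) to give the phenol. The closest known reaction type is the cycloaddition of 2-silyloxyfurans to acrylic dienophiles followed by bridge opening and dehydration to phenols. The one ring closed, the six-membered carbocycle, is formed by intermolecular (4+2) cycloaddition, both new bonds arising in the same operation. No stereocenter survives, since those of 6 and 7 (endo/exo mixtures of racemates) are erased on aromatisation. The selectivity required is regiochemical, formyl carbon next to the silyloxy carbon, and it is secured by the silyloxy and ring-oxygen donors, which make the alkyl-bearing furan carbon the nucleophilic terminus that pairs with the electrophilic β-carbon of acrolein; a stepwise conjugate addition followed by ring closure would converge on the same adduct. Acid is preferred to fluoride for the bridge opening so that the tertiary alkoxide of 7 cannot shed the acetate arm by retro-aldol cleavage.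

Step 4
Reactants: 8 methyl 2-(2,3-dibromo-5-formyl-4-hydroxyphenyl)acetate
Product: 10 methyl 2-(2,3-dibromo-4,5-dihydroxyphenyl)acetate, via aryl formate 9 (not isolated)
Conditions: 30% H2O2 (1.1 equiv), NaOH (1.0 equiv), degassed THF–H2O, 0 °C to rt; then NaHSO3, 1 M HCl
Reagents that add atoms: hydrogen peroxide, OO
Why: Dakin oxidation, in which hydroperoxide adds to the formyl group of the ortho-phenoxide, the aryl group migrates to oxygen to give formate 9 and this is hydrolysed in the flask; the single equivalent of base is taken up by the acidic phenol and then by the formic acid formed, so the methyl ester should not be saponified.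

Step 5
Reactants: 10 methyl 2-(2,3-dibromo-4,5-dihydroxyphenyl)acetate
Product: 11 2-(2,3-dibromo-4,5-dihydroxyphenyl)ethanol
Conditions: LiBH4 (4 equiv), THF, 0 to 40 °C; then 1 M HCl, MeOH
Reagents that add atoms: none
Why: Borohydride reduction of the methyl ester with LiBH4, used in excess because the two acidic phenols first consume hydride as hydrogen, leaves the aryl bromides untouched, and the acidic methanol work-up frees the catechol from boron.

Step 6
Reactants: 11 2-(2,3-dibromo-4,5-dihydroxyphenyl)ethanol
Product: 13 2-(2,3-dibromo-4,5-dihydroxyphenyl)ethyl hydrogen sulfate, via pyridinium sulfate salt 12 (not isolated)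
Conditions: SO3·pyridine (1.1 equiv), MeCN–DMF, 0 °C to rt; then H2O, sulfonic acid cation-exchange resin (H+ form), 0–5 °C, lyophilise
Reagents that add atoms: sulfur trioxide–pyridine complex, O=S(=O)([O-])[n+]1ccccc1
Why: O-Sulfation with the sulfur trioxide–amine complex in the absence of added base should favour the primary alcohol, because the dibrominated, mutually hydrogen-bonded phenols are poor neutral nucleophiles; cation exchange of pyridinium salt 12 then gives the hydrogen sulfate.

Compound list
1 | mucobromic acid (3,4-dibromo-5-hydroxyfuran-2(5H)-one, racemic lactol) | O=C1OC(O)C(Br)=C1Br | starting material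
2 | 1-(tert-butyldimethylsilyloxy)-1-methoxyethene | C=C(OC)O[Si](C)(C)C(C)(C)C | starting material
3 | methyl 2-(3,4-dibromo-5-oxo-2,5-dihydrofuran-2-yl)acetate (racemic) | COC(=O)CC1OC(=O)C(Br)=C1Br | intermediate
4 | methyl 2-[3,4-dibromo-5-(tert-butyldimethylsilyloxy)furan-2-yl]acetate | COC(=O)Cc1oc(O[Si](C)(C)C(C)(C)C)c(Br)c1Br | intermediate
5 | acrolein | C=CC=O | starting material
6 | methyl 2-[2,3-dibromo-4-(tert-butyldimethylsilyloxy)-5-formyl-7-oxabicyclo[2.2.1]hept-2-en-1-yl]acetate (racemic, endo/exo mixture) | COC(=O)CC12CC(C=O)C(O[Si](C)(C)C(C)(C)C)(O1)C(Br)=C2Br | intermediate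
7 | methyl 2-(2,3-dibromo-5-formyl-1-hydroxy-4-oxocyclohex-2-en-1-yl)acetate (racemic, diastereomer mixture) | COC(=O)CC1(O)CC(C=O)C(=O)C(Br)=C1Br | intermediate
8 | methyl 2-(2,3-dibromo-5-formyl-4-hydroxyphenyl)acetate | COC(=O)Cc1cc(C=O)c(O)c(Br)c1Br | intermediate
9 | methyl 2-(2,3-dibromo-5-formyloxy-4-hydroxyphenyl)acetate | COC(=O)Cc1cc(OC=O)c(O)c(Br)c1Br | intermediate
10 | methyl 2-(2,3-dibromo-4,5-dihydroxyphenyl)acetate | COC(=O)Cc1cc(O)c(O)c(Br)c1Br | intermediate
11 | 2-(2,3-dibromo-4,5-dihydroxyphenyl)ethanol | OCCc1cc(O)c(O)c(Br)c1Br | intermediate
12 | pyridinium 2-(2,3-dibromo-4,5-dihydroxyphenyl)ethyl sulfate | [O-]S(=O)(=O)OCCc1cc(O)c(O)c(Br)c1Br.c1cc[nH+]cc1 | intermediate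
13 | 2-(2,3-dibromo-4,5-dihydroxyphenyl)ethyl hydrogen sulfate | O=S(=O)(O)OCCc1cc(O)c(O)c(Br)c1Br | target

Total step count: 6. Longest linear sequence: 6 steps (1 to 13).

Steps most likely to fail

Step 3 (key step). The bromine-deactivated diene may lose its silyl group, or acrolein may polymerise, faster than the cycloaddition proceeds. The fallback sets out from 4 and replaces acrolein by methyl vinyl ketone, an enone that can be heated in large excess without polymerising. Thermal cycloaddition and the same acid work-up should give methyl 2-(5-acetyl-2,3-dibromo-4-hydroxyphenyl)acetate F1. Ketone Dakin oxidation of this ortho-hydroxyacetophenone (alkaline H2O2) converts the acetyl group into the C5 hydroxyl and comes back to the route at 10.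

Step 2. The amine may add to the β-bromo carbon with loss of bromide, or the silyl group may be lost by hydrolysis while the furan is handled. The fallback sets out from 3 and changes to amine-free hard enolisation with a sturdier silyl group. Deprotonation with LiN(SiMe3)2 in THF at −78 °C and O-silylation with triisopropylsilyl triflate should give methyl 2-[3,4-dibromo-5-(triisopropylsilyloxy)furan-2-yl]acetate F2. F2 is used in place of 4 under the conditions of step 3 and comes back to the route at 8.

Step 6. A phenolic hydroxyl may be sulfated in competition with the primary alcohol, or the sulfate may be lost by acid-catalysed hydrolysis during isolation. The fallback sets out from 11 and masks the catechol. Acetylation of the phenoxides with Ac2O in ice-cold aqueous NaOH, which spares the aliphatic alcohol, should give 2-(4,5-diacetoxy-2,3-dibromophenyl)ethanol F3. Sulfation with SO3·pyridine then gives pyridinium 2-(4,5-diacetoxy-2,3-dibromophenyl)ethyl sulfate F4. NH3 in MeOH removes both acetates without touching the sulfate ester and gives ammonium 2-(2,3-dibromo-4,5-dihydroxyphenyl)ethyl sulfate F5. Cation exchange (H+ form) comes back to the route at 13.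

Further compounds
F1 | step 3 | methyl 2-(5-acetyl-2,3-dibromo-4-hydroxyphenyl)acetate | COC(=O)Cc1cc(C(C)=O)c(O)c(Br)c1Br
F2 | step 2 | methyl 2-[3,4-dibromo-5-(triisopropylsilyloxy)furan-2-yl]acetate | COC(=O)Cc1oc(O[Si](C(C)C)(C(C)C)C(C)C)c(Br)c1Br
F3 | step 6 | 2-(4,5-diacetoxy-2,3-dibromophenyl)ethanol | CC(=O)Oc1cc(CCO)c(Br)c(Br)c1OC(C)=O
F4 | step 6 | pyridinium 2-(4,5-diacetoxy-2,3-dibromophenyl)ethyl sulfate | CC(=O)Oc1cc(CCOS(=O)(=O)[O-])c(Br)c(Br)c1OC(C)=O.c1cc[nH+]cc1
F5 | step 6 | ammonium 2-(2,3-dibromo-4,5-dihydroxyphenyl)ethyl sulfate | [NH4+].[O-]S(=O)(=O)OCCc1cc(O)c(O)c(Br)c1Br
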